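**Retrosynthetic overview**

1. The strategy rests on ring C: its O1–C2(aryl)=C3(OH)–C4(=O) array is a constitutional isomer of the spiro-oxirane of a 2-benzylidene-1-benzofuran-3-one (aurone epoxide) whose benzylic oxirane carbon already carries ring B. Ring C is therefore made last, by a hydroxide-induced five-to-six ring expansion, followed by 3-O-methylation and one acidic global deprotection.
2. The aurone is disconnected at its (Z)-enol ether C–O bond (AuCl-catalysed 5-exo-dig hydroalkoxylation) and at the carbinol–alkyne bond, giving ring A salicylaldehyde 20 and ring B arylacetylene 13.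
3. Ring B comes from 3-bromo-4-hydroxybenzaldehyde: O-allylation, Claisen rearrangement and cross-metathesis install the prenyl group, a B-alkyl Suzuki–Miyaura coupling at C–Br attaches the side chain, and the aldehyde is homologated to the alkyne.
4. The only stereocentre is bought with methyl (R)-3-hydroxy-2-methylpropanoate: its hydroxymethyl arm becomes the CH2OH of the target and its ester carbon becomes a chain carbon, which gives the (S) centre without any stereochemical operation.
5. Ring A comes from methyl 3,5-dihydroxy-4-methoxybenzoate (ester to aldehyde to phenol by Baeyer–Villiger oxidation, then ortho-formylation). Ring order: furanone ring (step 17), oxirane (step 18), ring C (step 19).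

Key step: step 19

Remark: 23, 24 and 26 form as mixtures of diastereomers, because new centres arise without control beside the fixed (S) centre of the chain; these centres become sp2 in steps 17 and 19, so the mixtures are carried on unseparated.

Abbreviations: MOM = methoxymethyl; TBS = tert-butyldimethylsilyl; ArB = 3-[(3S)-4-(TBS-oxy)-3-methylbutyl]-4-(methoxymethoxy)-5-(3-methylbut-2-en-1-yl)phenyl.

**Side-chain fragment**

Step 1
Reactants: 1 methyl (2R)-3-hydroxy-2-methylpropanoate
Product: 2 methyl (2R)-3-(TBS-oxy)-2-methylpropanoate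
Conditions: TBSCl, imidazole, CH2Cl2, 0 °C → rt
Reagents that add atoms: tert-butyldimethylsilyl chloride, CC(C)(C)[Si](C)(C)Cl
Why: Imidazole-promoted O-silylation of a primary alcohol is fast and non-enolising, so the α-centre is untouched.

Step 2
Reactants: 2 methyl (2R)-3-(TBS-oxy)-2-methylpropanoate
Product: 3 (2S)-3-(TBS-oxy)-2-methylpropan-1-ol
Conditions: i-Bu2AlH (2.5 equiv), CH2Cl2, −78 → 0 °C; aq. KNaC4H4O6
Reagents that add atoms: none
Why: Hydride reduction of the ester to the primary alcohol leaves the silyl ether and the stereocentre intact; the descriptor changes to S only because the CIP priorities change.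

Step 3
Reactants: 3 (2S)-3-(TBS-oxy)-2-methylpropan-1-ol
Product: 4 (2R)-3-(TBS-oxy)-2-methylpropanal
Conditions: (COCl)2, DMSO, CH2Cl2, −78 °C; Et3N, −78 → −20 °C; used at once without chromatography
Reagents that add atoms: none
Why: Swern oxidation at low temperature should give the α-branched aldehyde with minimal enolisation, and immediate use limits epimerisation.

Step 4
Reactants: 4 (2R)-3-(TBS-oxy)-2-methylpropanal
Product: 5 tert-butyldimethyl{[(2S)-2-methylbut-3-en-1-yl]oxy}silane
Conditions: Ph3PCH3Br, KN(SiMe3)2, THF, 0 °C; then 4, −78 °C → rt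
Reagents that add atoms: methyltriphenylphosphonium bromide, C[P+](c1ccccc1)(c1ccccc1)c1ccccc1.[Br-]
Why: Wittig methylenation with the preformed, salt-free ylide adds to the aldehyde faster than the α-proton is removed, so the centre is carried over unchanged and is no longer epimerisable afterwards.

**Ring B fragment**

Step 5
Reactants: 6 3-bromo-4-hydroxybenzaldehyde
Product: 7 3-bromo-4-(prop-2-en-1-yloxy)benzaldehyde
Conditions: allyl bromide, K2CO3, DMF, rt
Reagents that add atoms: allyl bromide, C=CCBr
Why: Williamson etherification of an acidic phenol with a reactive allylic halide.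

Step 6
Reactants: 7 3-bromo-4-(prop-2-en-1-yloxy)benzaldehyde
Product: 8 3-bromo-4-hydroxy-5-(prop-2-en-1-yl)benzaldehyde
Conditions: PhNEt2, 195 °C, argon
Reagents that add atoms: none
Why: The aromatic Claisen rearrangement ([3,3]-sigmatropic shift, then tautomerisation) delivers the allyl group to the only ortho position that bears hydrogen.

Step 7
Reactants: 8 3-bromo-4-hydroxy-5-(prop-2-en-1-yl)benzaldehyde
Product: 9 3-bromo-4-(methoxymethoxy)-5-(prop-2-en-1-yl)benzaldehyde
Conditions: MOMCl, i-Pr2NEt, CH2Cl2, 0 °C → rt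
Reagents that add atoms: chloromethyl methyl ether, COCCl
Why: O-alkylation of the acidic phenol gives the MOM acetal, which is stable to every basic, organometallic and oxidative step that follows.

Step 8
Reactants: 9 3-bromo-4-(methoxymethoxy)-5-(prop-2-en-1-yl)benzaldehyde
Product: 10 3-bromo-4-(methoxymethoxy)-5-(3-methylbut-2-en-1-yl)benzaldehyde
Conditions: 2-methylbut-2-ene (large excess), second-generation Grubbs catalyst RuCl2(=CHPh)(H2IMes)(PCy3) (5 mol %), CH2Cl2, 40 °C, sealed
Reagents that add atoms: 2-methylbut-2-ene, CC=C(C)C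
Why: Olefin cross-metathesis of the terminal allyl group with excess 2-methylbut-2-ene converts it into the prenyl group with loss of propene, and the aryl bromide, aldehyde and acetal are inert to the ruthenium carbene.

Step 9
Reactants: 5 tert-butyldimethyl{[(2S)-2-methylbut-3-en-1-yl]oxy}silane; 10 3-bromo-4-(methoxymethoxy)-5-(3-methylbut-2-en-1-yl)benzaldehyde
Product: 12 3-[(3S)-4-(TBS-oxy)-3-methylbutyl]-4-(methoxymethoxy)-5-(3-methylbut-2-en-1-yl)benzaldehyde, via alkylborane 11 (not isolated)
Conditions: 5 (1.3 equiv), 9-BBN-H, THF, 0 °C → rt; then 10, PdCl2(dppf) (5 mol %), aq. K3PO4, DMF, 60 °C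
Reagents that add atoms: 9-borabicyclo[3.3.1]nonane (9-BBN-H), B1C2CCCC1CCC2 (its boron cage is part of intermediate 11 only; 12 keeps just its hydrogen)
Why: Anti-Markovnikov hydroboration of the terminal alkene followed by B-alkyl Suzuki–Miyaura coupling forms the aryl–CH2 bond; the alkene is kept in slight excess so that no B–H remains to touch the aldehyde or the prenyl alkene, and the stereocentre is not involved.

Step 10
Reactants: 12 3-[(3S)-4-(TBS-oxy)-3-methylbutyl]-4-(methoxymethoxy)-5-(3-methylbut-2-en-1-yl)benzaldehyde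
Product: 13 tert-butyl{[(2S)-4-[5-ethynyl-2-(methoxymethoxy)-3-(3-methylbut-2-en-1-yl)phenyl]-2-methylbutyl]oxy}dimethylsilane (ArB–C≡CH)
Conditions: dimethyl (1-diazo-2-oxopropyl)phosphonate, K2CO3, MeOH, 0 °C → rt
Reagents that add atoms: dimethyl (1-diazo-2-oxopropyl)phosphonate, CC(=O)C(=[N+]=[N-])P(=O)(OC)OC
Why: Seyferth–Gilbert homologation with the Ohira–Bestmann reagent turns the non-enolisable aryl aldehyde into the terminal alkyne under mild carbonate conditions that spare the silyl ether and the acetal.

**Ring A fragment**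

Step 11
Reactants: 14 methyl 3,5-dihydroxy-4-methoxybenzoate
Product: 15 methyl 4-methoxy-3,5-bis(methoxymethoxy)benzoate
Conditions: MOMCl, i-Pr2NEt, CH2Cl2, 0 °C → rt
Reagents that add atoms: chloromethyl methyl ether, COCCl
Why: Double O-alkylation of the two equivalent phenols gives the bis-MOM ether.

Step 12
Reactants: 15 methyl 4-methoxy-3,5-bis(methoxymethoxy)benzoate
Product: 16 [4-methoxy-3,5-bis(methoxymethoxy)phenyl]methanol
Conditions: LiAlH4, THF, 0 °C
Reagents that add atoms: none
Why: Hydride reduction of the benzoate to the benzylic alcohol does not affect aryl ethers or acetals.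

Step 13
Reactants: 16 [4-methoxy-3,5-bis(methoxymethoxy)phenyl]methanol
Product: 17 4-methoxy-3,5-bis(methoxymethoxy)benzaldehyde
Conditions: MnO2, CH2Cl2, rt
Reagents that add atoms: none
Why: MnO2 oxidises benzylic alcohols selectively and stops at the aldehyde.

Step 14
Reactants: 17 4-methoxy-3,5-bis(methoxymethoxy)benzaldehyde
Product: 19 4-methoxy-3,5-bis(methoxymethoxy)phenol, via aryl formate 18 (not isolated)
Conditions: mCPBA, CH2Cl2, 0 °C → rt; then K2CO3 (cat.), MeOH, rt
Reagents that add atoms: 3-chloroperoxybenzoic acid, OOC(=O)c1cccc(Cl)c1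
Why: Baeyer–Villiger (Dakin-type) oxidation, in which the electron-rich aryl group migrates in preference to hydrogen to give the formate, and mild methanolysis then frees the phenol.

Step 15
Reactants: 19 4-methoxy-3,5-bis(methoxymethoxy)phenol
Product: 20 2-hydroxy-5-methoxy-4,6-bis(methoxymethoxy)benzaldehyde
Conditions: MgCl2, Et3N, (CH2O)n, MeCN, reflux
Reagents that add atoms: paraformaldehyde (as formaldehyde), C=O
Why: Magnesium-mediated ortho-formylation (Casnati–Skattebøl): the magnesium phenoxide delivers formaldehyde to an ortho carbon (the two are equivalent), a second formaldehyde oxidises the benzylic alkoxide by hydride transfer, and the weakly Lewis-acidic basic medium spares the MOM ethers.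

**Assembly**

Step 16
Reactants: 20 2-hydroxy-5-methoxy-4,6-bis(methoxymethoxy)benzaldehyde; 13 ArB–C≡CH
Product: 23 2-[1-hydroxy-3-(ArB)prop-2-yn-1-yl]-4-methoxy-3,5-bis(methoxymethoxy)phenol (both carbinol epimers), via sodium phenoxide 21 (not isolated), via lithium acetylide 22 (not isolated)
Conditions: 20, NaH, THF, 0 °C; 13 (1.3 equiv), n-BuLi, THF, −78 °C; combine, −78 → 0 °C; aq. NH4Cl
Reagents that add atoms: sodium hydride, [NaH] (sodium of intermediate 21 only); n-butyllithium, [Li]CCCC (lithium of intermediate 22 only)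
Why: 1,2-Addition of a lithium acetylide to the aldehyde forms the carbinol–alkyne bond; the phenol is deprotonated beforehand with NaH so that no acetylide is wasted as a base, and the new carbinol centre needs no control because step 17 oxidises it.

Step 17
Reactants: 23 2-[1-hydroxy-3-(ArB)prop-2-yn-1-yl]-4-methoxy-3,5-bis(methoxymethoxy)phenol
Product: 25 (2Z)-2-[(ArB)methylidene]-5-methoxy-4,6-bis(methoxymethoxy)-1-benzofuran-3(2H)-one (aurone), via aurone alcohol 24 (not isolated)
Conditions: AuCl (10 mol %), K2CO3 (10 mol %), MeCN, rt; filter; MnO2, CH2Cl2, rt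
Reagents that add atoms: none
Why: AuCl-catalysed anti-oxyauration of the alkyne by the phenol (5-exo-dig) followed by protodeauration gives the (Z)-enol ether, the sp3 carbinol rules out a conjugate six-ring pathway and the carbonate buffer suppresses ionisation of the carbinol, and MnO2 then oxidises the allylic-benzylic alcohol to the aurone without isolating the sensitive alcohol.

Step 18
Reactants: 25 (2Z)-2-[(ArB)methylidene]-5-methoxy-4,6-bis(methoxymethoxy)-1-benzofuran-3(2H)-one
Product: 26 3'-(ArB)-5-methoxy-4,6-bis(methoxymethoxy)-3H-spiro[1-benzofuran-2,2'-oxiran]-3-one (aurone epoxide; racemic oxirane, hence two diastereomers)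
Conditions: 30% aq. H2O2, aq. NaOH, MeOH–THF, 0 °C; aq. Na2SO3 as soon as 25 is consumed
Reagents that add atoms: hydrogen peroxide, OO
Why: Weitz–Scheffer nucleophilic epoxidation, in which hydroperoxide adds to the benzylidene carbon of the enone and the enolate closes the oxirane; the unactivated prenyl alkene is not attacked by a nucleophilic oxidant, and cold, short exposure with a reductive quench keeps the product from opening in the peroxide medium.

Step 19
Reactants: 26 3'-(ArB)-5-methoxy-4,6-bis(methoxymethoxy)-3H-spiro[1-benzofuran-2,2'-oxiran]-3-one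
Product: 29 2-(ArB)-3-hydroxy-6-methoxy-5,7-bis(methoxymethoxy)-4H-chromen-4-one, via ring-opened diketone 27 (not isolated), via rearranged diketone 28 (not isolated)
Conditions: NaOH (0.2 M), EtOH–H2O, degassed, argon, 0 °C → rt; aq. NH4Cl
Reagents that add atoms: water (delivered as hydroxide), O (by the mechanism below its oxygen becomes the C3 hydroxyl oxygen, while the former oxirane oxygen leaves as water)
Why: This is the alkali-induced ring expansion of an aurone epoxide to a flavonol, closest in type to the known base-mediated aurone epoxide rearrangement within the Algar–Flynn–Oyamada manifold: the lone pair of O1 helps the spiro C–O bond of the oxirane to open, hydroxide caps the oxocarbenium carbon, and the hemiketal collapses with cleavage of the old O1–C2 bond to the phenoxide α-hydroxy-1,2-diketone 27. Enolisation through the enediol moves the carbonyl to the benzylic carbon (28), and the phenoxide attacks this aroyl carbon in a 6-exo-trig closure that forms the new O1–C2 bond and ring C, after which loss of water gives the 3-hydroxy-γ-pyranone. No stereocentre is created: both oxirane carbons become sp2, so the two epoxide diastereomers converge, and the (S) centre of the chain is remote and not enolisable. The selectivity needed is six-ring closure over a benzilic acid-type shift or cleavage of 27 and over mere reclosure to the five-membered hemiketal. It is secured by the ortho phenoxide held beside the diketone, the fast enolisation of the doubly activated benzylic C–H and the irreversible dehydration to the conjugated, hydrogen-bonded flavonol, helped by dilute base, low temperature and exclusion of peroxide and oxygen. The MOM ethers, the primary silyl ether and the prenyl alkene are inert to cold dilute hydroxide.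

Step 20
Reactants: 29 2-(ArB)-3-hydroxy-6-methoxy-5,7-bis(methoxymethoxy)-4H-chromen-4-one
Product: 30 2-(ArB)-3,6-dimethoxy-5,7-bis(methoxymethoxy)-4H-chromen-4-one
Conditions: MeI, K2CO3, acetone, 40 °C
Reagents that add atoms: iodomethane, CI
Why: Williamson O-methylation of the acidic 3-hydroxyl, which is the only free hydroxyl in the molecule.

Step 21
Reactants: 30 2-(ArB)-3,6-dimethoxy-5,7-bis(methoxymethoxy)-4H-chromen-4-one
Product: 31 5,7-dihydroxy-2-{4-hydroxy-3-[(3S)-4-hydroxy-3-methylbutyl]-5-(3-methylbut-2-en-1-yl)phenyl}-3,6-dimethoxy-4H-chromen-4-one (target)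
Conditions: HCl (1.25 M in MeOH), MeOH, 0 °C → rt
Reagents that add atoms: none
Why: Acid-catalysed acetal exchange with methanol removes the three MOM groups and the same medium solvolyses the primary silyl ether; dilute acid at or below room temperature is chosen so that the prenyl group beside the freed 4'-hydroxyl does not cyclise or add HCl, and the stereocentre is not affected.

**Compound list**

1 | methyl (2R)-3-hydroxy-2-methylpropanoate | COC(=O)[C@H](C)CO | starting material
2 | methyl (2R)-3-(TBS-oxy)-2-methylpropanoate | COC(=O)[C@H](C)CO[Si](C)(C)C(C)(C)C | intermediate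
3 | (2S)-3-(TBS-oxy)-2-methylpropan-1-ol | OC[C@H](C)CO[Si](C)(C)C(C)(C)C | intermediate
4 | (2R)-3-(TBS-oxy)-2-methylpropanal | O=C[C@H](C)CO[Si](C)(C)C(C)(C)C | intermediate
5 | tert-butyldimethyl{[(2S)-2-methylbut-3-en-1-yl]oxy}silane | C=C[C@H](C)CO[Si](C)(C)C(C)(C)C | intermediate
6 | 3-bromo-4-hydroxybenzaldehyde | O=Cc1ccc(O)c(Br)c1 | starting material
7 | 3-bromo-4-(prop-2-en-1-yloxy)benzaldehyde | O=Cc1ccc(OCC=C)c(Br)c1 | intermediate
8 | 3-bromo-4-hydroxy-5-(prop-2-en-1-yl)benzaldehyde | O=Cc1cc(CC=C)c(O)c(Br)c1 | intermediate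
9 | 3-bromo-4-(methoxymethoxy)-5-(prop-2-en-1-yl)benzaldehyde | O=Cc1cc(CC=C)c(OCOC)c(Br)c1 | intermediate
10 | 3-bromo-4-(methoxymethoxy)-5-(3-methylbut-2-en-1-yl)benzaldehyde | O=Cc1cc(CC=C(C)C)c(OCOC)c(Br)c1 | intermediate
11 | 9-[(3S)-4-(TBS-oxy)-3-methylbutyl]-9-borabicyclo[3.3.1]nonane (formed in the flask, not isolated) | B1(CC[C@H](C)CO[Si](C)(C)C(C)(C)C)C2CCCC1CCC2 | intermediate
12 | 3-[(3S)-4-(TBS-oxy)-3-methylbutyl]-4-(methoxymethoxy)-5-(3-methylbut-2-en-1-yl)benzaldehyde | O=Cc1cc(CC=C(C)C)c(OCOC)c(CC[C@H](C)CO[Si](C)(C)C(C)(C)C)c1 | intermediate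
13 | tert-butyl{[(2S)-4-[5-ethynyl-2-(methoxymethoxy)-3-(3-methylbut-2-en-1-yl)phenyl]-2-methylbutyl]oxy}dimethylsilane | C#Cc1cc(CC=C(C)C)c(OCOC)c(CC[C@H](C)CO[Si](C)(C)C(C)(C)C)c1 | intermediate
14 | methyl 3,5-dihydroxy-4-methoxybenzoate | COC(=O)c1cc(O)c(OC)c(O)c1 | starting material
15 | methyl 4-methoxy-3,5-bis(methoxymethoxy)benzoate | COC(=O)c1cc(OCOC)c(OC)c(OCOC)c1 | intermediate
16 | [4-methoxy-3,5-bis(methoxymethoxy)phenyl]methanol | OCc1cc(OCOC)c(OC)c(OCOC)c1 | intermediate
17 | 4-methoxy-3,5-bis(methoxymethoxy)benzaldehyde | O=Cc1cc(OCOC)c(OC)c(OCOC)c1 | intermediate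
18 | 4-methoxy-3,5-bis(methoxymethoxy)phenyl formate (formed in the flask, not isolated) | O=COc1cc(OCOC)c(OC)c(OCOC)c1 | intermediate
19 | 4-methoxy-3,5-bis(methoxymethoxy)phenol | Oc1cc(OCOC)c(OC)c(OCOC)c1 | intermediate
20 | 2-hydroxy-5-methoxy-4,6-bis(methoxymethoxy)benzaldehyde | O=Cc1c(O)cc(OCOC)c(OC)c1OCOC | intermediate
21 | sodium 2-formyl-4-methoxy-3,5-bis(methoxymethoxy)phenoxide (formed in the flask, not isolated) | [Na+].[O-]c1cc(OCOC)c(OC)c(OCOC)c1C=O | intermediate
22 | lithium acetylide of 13 (formed in the flask, not isolated) | [Li]C#Cc1cc(CC=C(C)C)c(OCOC)c(CC[C@H](C)CO[Si](C)(C)C(C)(C)C)c1 | intermediate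
23 | 2-[1-hydroxy-3-(ArB)prop-2-yn-1-yl]-4-methoxy-3,5-bis(methoxymethoxy)phenol, both carbinol epimers | OC(C#Cc1cc(CC=C(C)C)c(OCOC)c(CC[C@H](C)CO[Si](C)(C)C(C)(C)C)c1)c1c(O)cc(OCOC)c(OC)c1OCOC | intermediate
24 | (2Z)-2-[(ArB)methylidene]-5-methoxy-4,6-bis(methoxymethoxy)-2,3-dihydro-1-benzofuran-3-ol, both carbinol epimers (formed in the flask, not isolated) | OC1c2c(OCOC)c(OC)c(OCOC)cc2O/C1=C\c1cc(CC=C(C)C)c(OCOC)c(CC[C@H](C)CO[Si](C)(C)C(C)(C)C)c1 | intermediate
25 | (2Z)-2-[(ArB)methylidene]-5-methoxy-4,6-bis(methoxymethoxy)-1-benzofuran-3(2H)-one | O=C1c2c(OCOC)c(OC)c(OCOC)cc2O/C1=C\c1cc(CC=C(C)C)c(OCOC)c(CC[C@H](C)CO[Si](C)(C)C(C)(C)C)c1 | intermediate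
26 | 3'-(ArB)-5-methoxy-4,6-bis(methoxymethoxy)-3H-spiro[1-benzofuran-2,2'-oxiran]-3-one, racemic oxirane | COCOc1cc2OC3(OC3c3cc(CC=C(C)C)c(OCOC)c(CC[C@H](C)CO[Si](C)(C)C(C)(C)C)c3)C(=O)c2c(OCOC)c1OC | intermediate
27 | 3-hydroxy-1-[2-hydroxy-5-methoxy-4,6-bis(methoxymethoxy)phenyl]-3-(ArB)propane-1,2-dione, present as its phenoxide (formed in the flask, not isolated) | O=C(C(=O)C(O)c1cc(CC=C(C)C)c(OCOC)c(CC[C@H](C)CO[Si](C)(C)C(C)(C)C)c1)c1c(O)cc(OCOC)c(OC)c1OCOC | intermediate
28 | 2-hydroxy-1-[2-hydroxy-5-methoxy-4,6-bis(methoxymethoxy)phenyl]-3-(ArB)propane-1,3-dione, present as its phenoxide (formed in the flask, not isolated) | O=C(C(O)C(=O)c1cc(CC=C(C)C)c(OCOC)c(CC[C@H](C)CO[Si](C)(C)C(C)(C)C)c1)c1c(O)cc(OCOC)c(OC)c1OCOC | intermediate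
29 | 2-(ArB)-3-hydroxy-6-methoxy-5,7-bis(methoxymethoxy)-4H-chromen-4-one | COCOc1cc2oc(-c3cc(CC=C(C)C)c(OCOC)c(CC[C@H](C)CO[Si](C)(C)C(C)(C)C)c3)c(O)c(=O)c2c(OCOC)c1OC | intermediate
30 | 2-(ArB)-3,6-dimethoxy-5,7-bis(methoxymethoxy)-4H-chromen-4-one | COCOc1cc2oc(-c3cc(CC=C(C)C)c(OCOC)c(CC[C@H](C)CO[Si](C)(C)C(C)(C)C)c3)c(OC)c(=O)c2c(OCOC)c1OC | intermediate
31 | 5,7-dihydroxy-2-{4-hydroxy-3-[(3S)-4-hydroxy-3-methylbutyl]-5-(3-methylbut-2-en-1-yl)phenyl}-3,6-dimethoxy-4H-chromen-4-one | COc1c(O)cc2oc(-c3cc(CC=C(C)C)c(O)c(CC[C@H](C)CO)c3)c(OC)c(=O)c2c1O | target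

**Step count**

Total: 21 steps. Longest linear sequence: 12 steps (steps 5–10 and 16–21 from 6; the same length from 1 through steps 1–4, 9, 10 and 16–21).

**Steps most likely to fail, with fallbacks**

Step 19 (key ring expansion). The ring-opened diketone may be diverted before it closes: a benzilic acid-type 1,2-shift, retro-Claisen cleavage, or reclosure to the five-membered hemiketal without dehydration would drain material away from the pyranone. The fallback leaves the aurone manifold and builds ring C directly with known reactions. It sets out from 23, which is oxidised with MnO2 in CH2Cl2 to the ynone 1-[2-hydroxy-5-methoxy-4,6-bis(methoxymethoxy)phenyl]-3-(ArB)prop-2-yn-1-one F1. Et2NH in EtOH at rt adds to the ynone to give an enaminone that the phenol closes by addition–elimination, giving the flavone 2-(ArB)-6-methoxy-5,7-bis(methoxymethoxy)-4H-chromen-4-one F2. C3 of F2 is lithiated with LiN(i-Pr)2 in THF at −78 °C and trapped with B(OMe)3 as the dimethyl 3-boronate of the flavone F3, which is oxidised without isolation with H2O2 and aq. NaOH to the 3-hydroxyflavone. The fallback comes back to the route at 29.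

Step 16 (acetylide addition). The aldehyde reacts as an electron-rich, doubly ortho-substituted phenoxide, so 1,2-addition may be slow and incomplete and would then demand a large excess of the most valuable fragment. The fallback masks the phenol so that a neutral aldehyde is attacked. It sets out from 20, which is O-allylated (allyl bromide, K2CO3, DMF) to 5-methoxy-4,6-bis(methoxymethoxy)-2-(prop-2-en-1-yloxy)benzaldehyde F4. Addition of the lithium acetylide 22 (1.1 equiv, THF, −78 °C) gives the O-allyl propargylic alcohol 1-[5-methoxy-4,6-bis(methoxymethoxy)-2-(prop-2-en-1-yloxy)phenyl]-3-(ArB)prop-2-yn-1-ol F5. Tsuji–Trost deallylation with Pd(PPh3)4 (cat.) and morpholine in THF at rt frees the phenol; the C-prenyl group carries no leaving group and is inert. The fallback comes back to the route at 23.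

Step 21 (global deprotection). Once the 4'-hydroxyl is free, Brønsted acid may drive cyclisation of the neighbouring prenyl group to a dimethylchromane or addition of HCl or methanol across the alkene, in competition with slow cleavage of the hindered MOM ethers. The fallback uses no protic acid and removes the groups in two orthogonal stages. It sets out from 30: TMSOTf and 2,2′-bipyridyl in CH2Cl2 at 0 °C convert the three aryl MOM ethers, through the N-(methoxymethyl)bipyridinium salt, into 2-{3-[(3S)-4-(TBS-oxy)-3-methylbutyl]-5-(3-methylbut-2-en-1-yl)-4-[(trimethylsilyl)oxy]phenyl}-3,6-dimethoxy-5,7-bis[(trimethylsilyl)oxy]-4H-chromen-4-one F6, which is not isolated. Bu4NF in THF, buffered with AcOH, then cleaves the three aryl silyl ethers and the primary TBS ether. The fallback comes back to the route at 31.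

**Further compounds**

F1 | step 19 | 1-[2-hydroxy-5-methoxy-4,6-bis(methoxymethoxy)phenyl]-3-(ArB)prop-2-yn-1-one | O=C(C#Cc1cc(CC=C(C)C)c(OCOC)c(CC[C@H](C)CO[Si](C)(C)C(C)(C)C)c1)c1c(O)cc(OCOC)c(OC)c1OCOC
F2 | step 19 | 2-(ArB)-6-methoxy-5,7-bis(methoxymethoxy)-4H-chromen-4-one | COCOc1cc2oc(-c3cc(CC=C(C)C)c(OCOC)c(CC[C@H](C)CO[Si](C)(C)C(C)(C)C)c3)cc(=O)c2c(OCOC)c1OC
F3 | step 19 | dimethyl [2-(ArB)-6-methoxy-5,7-bis(methoxymethoxy)-4-oxo-4H-chromen-3-yl]boronate | COCOc1cc2oc(-c3cc(CC=C(C)C)c(OCOC)c(CC[C@H](C)CO[Si](C)(C)C(C)(C)C)c3)c(B(OC)OC)c(=O)c2c(OCOC)c1OC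
F4 | step 16 | 5-methoxy-4,6-bis(methoxymethoxy)-2-(prop-2-en-1-yloxy)benzaldehyde | O=Cc1c(OCC=C)cc(OCOC)c(OC)c1OCOC
F5 | step 16 | 1-[5-methoxy-4,6-bis(methoxymethoxy)-2-(prop-2-en-1-yloxy)phenyl]-3-(ArB)prop-2-yn-1-ol, both carbinol epimers | OC(C#Cc1cc(CC=C(C)C)c(OCOC)c(CC[C@H](C)CO[Si](C)(C)C(C)(C)C)c1)c1c(OCC=C)cc(OCOC)c(OC)c1OCOC
F6 | step 21 | 2-{3-[(3S)-4-(TBS-oxy)-3-methylbutyl]-5-(3-methylbut-2-en-1-yl)-4-[(trimethylsilyl)oxy]phenyl}-3,6-dimethoxy-5,7-bis[(trimethylsilyl)oxy]-4H-chromen-4-one | COc1c(O[Si](C)(C)C)cc2oc(-c3cc(CC=C(C)C)c(O[Si](C)(C)C)c(CC[C@H](C)CO[Si](C)(C)C(C)(C)C)c3)c(OC)c(=O)c2c1O[Si](C)(C)C
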